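In a closed vessel at constant volume the slope of the product curve is the rate itself. You ask for a quick number, and your hunch is that one curve cannot part substrate from partner; I will still commit to a number for partner, at the price of two assumptions, both stated below.

in all of them: free catalyst 4.3 mol%
- zeta: substrate 0.12 M; partner 1.3 equiv; run made earlier
- flask: substrate 0.059 M; partner 1.30 equiv

zeta run (percent of the substrate charged)

| time / h | product / % | substrate / % |
|---|---|---|
| 1.00 | 10.8 | 89.1 |
| 1.33 | 13.5 | 85.5 |
| 2.00 | 18.4 | 80.3 |
| 3.00 | 25.4 | 73.0 |
| 5.00 | 35.6 | 63.2 |
| 8.00 | 46.6 | 51.8 |
| 12.0 | 56.4 | 41.3 |

(readings scatter by 0.3 percentage points)

- what was read earlier has a scatter of 0.3 percentage points, one standard deviation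
- no earlier run changes the charge of free catalyst; that part of a forecast is a guess
- no earlier run changes the charge of partner; that part of a forecast is a guess

* apparent order in free catalyst when 20% of the substrate are converted (percent change of the rate of making product for one percent more free catalyst charged)
* apparent order in partner when 20% of the substrate are converted (percent change of the rate of making product for one percent more partner charged)

I take two stretches of the zeta run, in fractions of the charge, and count partner as falling by product over its equivalents. The early stretch makes 0.0760 h⁻¹ with substrate at 0.847 and partner at 0.888. The late stretch makes 0.0245 h⁻¹ with substrate at 0.466 and partner at 0.604. Now I go to logarithms: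

decades of rate per decade of substrate = 1.89

decades of partner per decade of substrate = 0.644

If I grant first order in substrate, the excess slope belongs to partner, and dividing it by partner's fall gives the one-curve partner order:

one-curve partner order = (1.89 − 1) / 0.644 = 1.38

The flask keeps the equivalents and the loading at about half the concentration, so I carry this number to it. No run varies the charge of partner, so this number stays an estimate, and no run varies the free catalyst, so there I guess first order.

The forecast parts from me on partner, giving 0.6 for partner and 0.95 for free catalyst, and says of itself: “This is a guess, as neither charge was varied.”

The flask gives 1.4 for partner and 1.2 for free catalyst.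

    catalyst intermediate B ⇌ free catalyst + product (K = 0.0680 M, k = 26.0 h⁻¹)
    partner ⇌ dormant form (K = 0.720, k = 0.0709 h⁻¹)
    partner + free catalyst → catalyst intermediate A (k = 22.7 M⁻¹ h⁻¹)
    substrate + catalyst intermediate A ⇌ catalyst intermediate B (K = 170 M⁻¹, k = 2240 M⁻¹ h⁻¹)

My 1.38 stands beside 1.4, but in this flask my count of partner does not hold. After 4.00 h this flask has 65.4% of its partner, less than the 84.7% that my count from product gives, and dormant form holds 18.6% of the partner charge. That step, both ways, carries a part of the order: without it the same flask gives 1.1, which is 0.245 below the actual order.

The numbers in the tables come from a simulation for substances that don't exist.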